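The disconnection is the bond between ring A C1 and its CO2CH3 carbon. Without that ester, ring A (C2 OH, C3 CH3, C4 OH, C6 CH2O) has a mirror plane through C3 and C6, so the benzyl alcohol can be iodinated at only one kind of position. Its oxygen can also be acylated by ring B while no ester sits beside it, which excludes a phthalide. One palladium-catalysed operation then unites the aryl iodide, CO and methanol, making the C1–carbonyl and carbonyl–OCH3 bonds. The precursor is the complete two-ring benzyl ester: iodine on ring A C1, four phenols as MOM ethers, the ring B aldehyde as its dimethyl acetal.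

Key step: step 10

Remark: the target has no stereocentre, so no step has to control configuration.
Remark: the ring B acid is never set free, because a dimethyl acetal on so electron-rich a ring would not survive the aqueous acid needed to protonate its carboxylate. The ester bond is therefore made by alkylating the lithium carboxylate (step 9). The acetal-bearing compounds 11, 14 and 17 are purified on Et3N-deactivated silica.

Step 1
Reactants: 1 3,5-dihydroxy-4-methylbenzoic acid
Product: 2 methoxymethyl 3,5-bis(methoxymethoxy)-4-methylbenzoate
Conditions: MOMCl, i-Pr2NEt, DMF, 0 °C to rt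
Reagents that add atoms: chloromethyl methyl ether, COCCl
Why: O-alkylation of the two phenols and the carboxylic acid by the α-chloro ether (MOM protection, a Williamson-type substitution) should be complete with excess reagent, and the methoxymethyl ester formed at the acid is consumed in the next step.

Step 2
Reactants: 2 methoxymethyl 3,5-bis(methoxymethoxy)-4-methylbenzoate
Product: 3 [3,5-bis(methoxymethoxy)-4-methylphenyl]methanol
Conditions: LiAlH4, THF, 0 °C; Na2SO4·10H2O quench
Reagents that add atoms: none
Why: LiAlH4 reduction of an ester to the primary alcohol is reliable, aryl MOM ethers are inert to hydride, and the methoxymethyl group of the ester leaves as methanol.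

Step 3
Reactants: 3 [3,5-bis(methoxymethoxy)-4-methylphenyl]methanol
Product: 4 [2-iodo-3,5-bis(methoxymethoxy)-4-methylphenyl]methanol
Conditions: NIS (1.0 equiv), MeCN, 0 °C to rt, dark
Reagents that add atoms: N-iodosuccinimide, O=C1CCC(=O)N1I
Why: Electrophilic aromatic iodination should occur ortho to one OMOM and para to the other; because C2 and C6 of 3 are equivalent and C4 carries the methyl group, only one mono-iodide can form, and one equivalent of NIS at low temperature holds back the diiodide.

Step 4
Reactants: 4 [2-iodo-3,5-bis(methoxymethoxy)-4-methylphenyl]methanol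
Product: 5 1-(bromomethyl)-2-iodo-3,5-bis(methoxymethoxy)-4-methylbenzene
Conditions: CBr4, PPh3, CH2Cl2, 0 °C
Reagents that add atoms: carbon tetrabromide, BrC(Br)(Br)Br
Why: The Appel reaction converts the primary benzylic alcohol into the bromide under neutral conditions that spare the MOM ethers and the aryl iodide, and the bromide, having no ortho or para oxygen, should be stable to isolation.

Step 5
Reactants: 6 orcinol (5-methylbenzene-1,3-diol)
Product: 7 1,3-bis(methoxymethoxy)-5-methylbenzene
Conditions: MOMCl, i-Pr2NEt, CH2Cl2, 0 °C to rt
Reagents that add atoms: chloromethyl methyl ether, COCCl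
Why: Williamson-type O-alkylation of both phenols with MOMCl (MOM protection) installs the groups that direct the metalation in step 6.

Step 6
Reactants: 7 1,3-bis(methoxymethoxy)-5-methylbenzene
Product: 9 2,6-bis(methoxymethoxy)-4-methylbenzaldehyde, via aryllithium 8 (not isolated)
Conditions: n-BuLi, TMEDA, THF, 0 °C; DMF; H2O
Reagents that add atoms: N,N-dimethylformamide, CN(C)C=O
Why: Directed ortho-metalation removes the proton at C2, the only position flanked by two OMOM groups, and formylation of the aryllithium with DMF gives the aldehyde after aqueous collapse of the hemiaminal alkoxide.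

Step 7
Reactants: 9 2,6-bis(methoxymethoxy)-4-methylbenzaldehyde
Product: 10 3-bromo-2,6-bis(methoxymethoxy)-4-methylbenzaldehyde
Conditions: NBS (1.0 equiv), MeCN, 0 °C to rt
Reagents that add atoms: N-bromosuccinimide, O=C1CCC(=O)N1Br
Why: Electrophilic aromatic bromination should go to C3, which is equivalent to C5 by symmetry, ortho and para to the two OMOM groups and meta to the formyl group, so one equivalent of NBS gives a single mono-bromide.

Step 8
Reactants: 10 3-bromo-2,6-bis(methoxymethoxy)-4-methylbenzaldehyde
Product: 11 1-bromo-3-(dimethoxymethyl)-2,4-bis(methoxymethoxy)-6-methylbenzene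
Conditions: HC(OMe)3, PPTS (cat.), CH2Cl2, rt; Et3N quench
Reagents that add atoms: trimethyl orthoformate, COC(OC)OC
Why: Acid-catalysed acetalisation with an orthoester, driven by irreversible formation of methyl formate, should mask the aldehyde for the organolithium step, while a pyridinium acid in an alcohol-free medium is too weak to exchange the aryl MOM ethers.

Step 9
Reactants: 11 1-bromo-3-(dimethoxymethyl)-2,4-bis(methoxymethoxy)-6-methylbenzene; 5 1-(bromomethyl)-2-iodo-3,5-bis(methoxymethoxy)-4-methylbenzene
Product: 14 [2-iodo-3,5-bis(methoxymethoxy)-4-methylphenyl]methyl 3-(dimethoxymethyl)-2,4-bis(methoxymethoxy)-6-methylbenzoate, via aryllithium 12 (not isolated), via lithium carboxylate 13 (not isolated)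
Conditions: 11, n-BuLi, THF, −78 °C; CO2, −78 °C to rt; evaporate; then 5, DMF, rt to 40 °C
Reagents that add atoms: carbon dioxide, O=C=O
Why: Bromine–lithium exchange, carboxylation of the aryllithium and SN2 O-alkylation of the resulting carboxylate by the benzylic bromide should deliver the hindered ester without using the shielded carbonyl as an electrophile and without acidifying the carboxylate, which the acid-labile dimethyl acetal would not survive.

Step 10
Reactants: 14 [2-iodo-3,5-bis(methoxymethoxy)-4-methylphenyl]methyl 3-(dimethoxymethyl)-2,4-bis(methoxymethoxy)-6-methylbenzoate; 15 carbon monoxide; 16 methanol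
Product: 17 methyl 6-{[3-(dimethoxymethyl)-2,4-bis(methoxymethoxy)-6-methylbenzoyl]oxymethyl}-2,4-bis(methoxymethoxy)-3-methylbenzoate
Conditions: Pd(OAc)2 (10 mol %), 1,1'-bis(diphenylphosphino)ferrocene (12 mol %), Et3N, CO (5 bar), MeOH–DMF 1:2, 70 °C
Reagents that add atoms: carbon monoxide, [C-]#[O+]; methanol, CO
Why: Pd(OAc)2 is reduced in situ to a zerovalent palladium–diphosphine complex that inserts into the C–I bond of 14; CO then coordinates and undergoes migratory insertion to an aroyl complex of divalent palladium, and methanol, assisted by Et3N, cleaves it to the methyl ester while the base takes up HI and zerovalent palladium is regenerated. This is the well-established palladium-catalysed alkoxycarbonylation of aryl iodides. No ring closes and no stereocentre forms. The step needs chemoselectivity only: the C–I bond is the sole site for oxidative addition, the benzylic oxygen is already acylated so it cannot capture the aroyl palladium intermediate as a phthalide, and the ring B ester, flanked by 6-CH3 and 2-OMOM, should resist methanolysis by Et3N in methanol. Site selectivity was settled in step 3, where iodine entered one of two equivalent carbons of the symmetric alcohol 3, and the wide-bite-angle ferrocenyl diphosphine is chosen to drive CO insertion and alcoholysis at the doubly ortho-substituted carbon.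

Step 11
Reactants: 17 methyl 6-{[3-(dimethoxymethyl)-2,4-bis(methoxymethoxy)-6-methylbenzoyl]oxymethyl}-2,4-bis(methoxymethoxy)-3-methylbenzoate
Product: 18 methyl 6-{[(3-formyl-2,4-dihydroxy-6-methylbenzoyl)oxy]methyl}-2,4-dihydroxy-3-methylbenzoate
Conditions: 3 M aq. HCl–THF 1:3, 40 °C, dilute
Reagents that add atoms: water, O
Why: Acid-catalysed hydrolysis of the four aryl MOM acetals and of the dimethyl acetal (global deprotection) should release the phenols and the aldehyde in one operation, while both esters, each hydrogen-bonded to an ortho phenol, and the benzylic C–O bond, which has no ortho or para oxygen donor, should survive dilute acid at mild temperature.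

Compound list
1 | 3,5-dihydroxy-4-methylbenzoic acid | Cc1c(O)cc(cc1O)C(=O)O | starting material
2 | methoxymethyl 3,5-bis(methoxymethoxy)-4-methylbenzoate | COCOC(=O)c1cc(OCOC)c(C)c(OCOC)c1 | intermediate
3 | [3,5-bis(methoxymethoxy)-4-methylphenyl]methanol | COCOc1cc(CO)cc(OCOC)c1C | intermediate
4 | [2-iodo-3,5-bis(methoxymethoxy)-4-methylphenyl]methanol | COCOc1cc(CO)c(I)c(OCOC)c1C | intermediate
5 | 1-(bromomethyl)-2-iodo-3,5-bis(methoxymethoxy)-4-methylbenzene | COCOc1cc(CBr)c(I)c(OCOC)c1C | intermediate
6 | orcinol (5-methylbenzene-1,3-diol) | Cc1cc(O)cc(O)c1 | starting material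
7 | 1,3-bis(methoxymethoxy)-5-methylbenzene | COCOc1cc(C)cc(OCOC)c1 | intermediate
8 | [2,6-bis(methoxymethoxy)-4-methylphenyl]lithium | [Li]c1c(OCOC)cc(C)cc1OCOC | intermediate
9 | 2,6-bis(methoxymethoxy)-4-methylbenzaldehyde | COCOc1cc(C)cc(OCOC)c1C=O | intermediate
10 | 3-bromo-2,6-bis(methoxymethoxy)-4-methylbenzaldehyde | COCOc1cc(C)c(Br)c(OCOC)c1C=O | intermediate
11 | 1-bromo-3-(dimethoxymethyl)-2,4-bis(methoxymethoxy)-6-methylbenzene | COCOc1cc(C)c(Br)c(OCOC)c1C(OC)OC | intermediate
12 | [3-(dimethoxymethyl)-2,4-bis(methoxymethoxy)-6-methylphenyl]lithium | [Li]c1c(C)cc(OCOC)c(C(OC)OC)c1OCOC | intermediate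
13 | lithium 3-(dimethoxymethyl)-2,4-bis(methoxymethoxy)-6-methylbenzoate | [Li+].[O-]C(=O)c1c(C)cc(OCOC)c(C(OC)OC)c1OCOC | intermediate
14 | [2-iodo-3,5-bis(methoxymethoxy)-4-methylphenyl]methyl 3-(dimethoxymethyl)-2,4-bis(methoxymethoxy)-6-methylbenzoate | COCOc1cc(COC(=O)c2c(C)cc(OCOC)c(C(OC)OC)c2OCOC)c(I)c(OCOC)c1C | intermediate
15 | carbon monoxide | [C-]#[O+] | starting material
16 | methanol | CO | starting material
17 | methyl 6-{[3-(dimethoxymethyl)-2,4-bis(methoxymethoxy)-6-methylbenzoyl]oxymethyl}-2,4-bis(methoxymethoxy)-3-methylbenzoate | COC(=O)c1c(COC(=O)c2c(C)cc(OCOC)c(C(OC)OC)c2OCOC)cc(OCOC)c(C)c1OCOC | intermediate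
18 | methyl 6-{[(3-formyl-2,4-dihydroxy-6-methylbenzoyl)oxy]methyl}-2,4-dihydroxy-3-methylbenzoate | COC(=O)c1c(COC(=O)c2c(C)cc(O)c(C=O)c2O)cc(O)c(C)c1O | target

Total steps: 11. Longest linear sequence: 7 steps (steps 1, 2, 3, 4, 9, 10, 11; the ring B branch through steps 5 to 8 is equally long).

Steps most likely to fail

Step 10. Oxidative addition and CO insertion at an iodide flanked by the CH2O-acyl group and an OMOM group may be slow. Reductive loss of iodine (hydride from methanol or Et3N) could then overtake carbonylation. The fallback sets out from 14 and comes back at 17, replacing the catalytic cycle by a stoichiometric arylmetal. Iodine–magnesium exchange with i-PrMgCl·LiCl in THF at −20 °C should give [2-({[3-(dimethoxymethyl)-2,4-bis(methoxymethoxy)-6-methylbenzoyl]oxy}methyl)-4,6-bis(methoxymethoxy)-5-methylphenyl]magnesium chloride F1, which is acylated in the same flask with methyl chloroformate to give 17. This is open only because the ring B aldehyde is masked as its acetal, and the ring B ester carbonyl is shielded on both sides against the Grignard reagents.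

Step 9. Exchange or carboxylation may be incomplete, or the tightly ion-paired lithium carboxylate may alkylate sluggishly so that the benzylic bromide is consumed by other nucleophiles. The fallback sets out from 13 (made from 11 as in step 9) and from alcohol 4, and comes back at 14, replacing the SN2 alkylation by a redox condensation. In the anhydrous THF solution, 13 is protonated at −40 °C with exactly one equivalent of HCl in dioxane to give 3-(dimethoxymethyl)-2,4-bis(methoxymethoxy)-6-methylbenzoic acid F2, which is not isolated. Without water the acetal cannot hydrolyse. Alcohol 4, PPh3 and DIAD are then added (0 °C to rt) for a Mitsunobu esterification, in which the hindered acid acts as the O-nucleophile.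

Step 11. The non-chelated MOM ethers may cleave slowly in warm aqueous acid. That gives time for liberated formaldehyde to alkylate ring A C5, or for the neighbouring C1 ester to assist loss of the ring B acid. The fallback sets out from 17 and comes back at 18, unmasking in stages without hot Brønsted acid.
- PPTS in wet acetone at rt should remove only the dimethyl acetal, giving methyl 6-{[3-formyl-2,4-bis(methoxymethoxy)-6-methylbenzoyl]oxymethyl}-2,4-bis(methoxymethoxy)-3-methylbenzoate F3.
- Me3SiOTf and 2,2'-bipyridyl in CH2Cl2 at 0 °C then transfer silyl groups to the four aryl oxygens, giving methyl 6-{[3-formyl-6-methyl-2,4-bis(trimethylsilyloxy)benzoyl]oxymethyl}-3-methyl-2,4-bis(trimethylsilyloxy)benzoate F4, which is not isolated. The methoxymethyl groups leave on the pyridine nitrogen and not as free formaldehyde.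
- Water at rt hydrolyses the aryl silyl ethers to 18.

Further compounds
F1 | step 10 | [2-({[3-(dimethoxymethyl)-2,4-bis(methoxymethoxy)-6-methylbenzoyl]oxy}methyl)-4,6-bis(methoxymethoxy)-5-methylphenyl]magnesium chloride | COCOc1cc(COC(=O)c2c(C)cc(OCOC)c(C(OC)OC)c2OCOC)c([Mg]Cl)c(OCOC)c1C
F2 | step 9 | 3-(dimethoxymethyl)-2,4-bis(methoxymethoxy)-6-methylbenzoic acid | OC(=O)c1c(C)cc(OCOC)c(C(OC)OC)c1OCOC
F3 | step 11 | methyl 6-{[3-formyl-2,4-bis(methoxymethoxy)-6-methylbenzoyl]oxymethyl}-2,4-bis(methoxymethoxy)-3-methylbenzoate | COC(=O)c1c(COC(=O)c2c(C)cc(OCOC)c(C=O)c2OCOC)cc(OCOC)c(C)c1OCOC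
F4 | step 11 | methyl 6-{[3-formyl-6-methyl-2,4-bis(trimethylsilyloxy)benzoyl]oxymethyl}-3-methyl-2,4-bis(trimethylsilyloxy)benzoate | COC(=O)c1c(COC(=O)c2c(C)cc(O[Si](C)(C)C)c(C=O)c2O[Si](C)(C)C)cc(O[Si](C)(C)C)c(C)c1O[Si](C)(C)C
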